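**Plan**
1. The lactone C3–CH2 bond is cut first (enolate alkylation): it separates benzylic bromide 16 (dihydrobenzofuran half, fragment 1) from β-benzyl lactone 39 (diol-wing half, fragment 2).
2. In 16 the bond between the fused arene and C3 of the dihydrobenzofuran is traced back to a 1,2-aryl shift in (2S)-flavanone 8; the C2–aryl bond of 8 comes from a rhodium/chiral-diene conjugate addition to chromone 4.
3. The feature that allows this: C3 of the dihydrobenzofuran is bonded to the fused arene carbon C3a, to C2 (which carries the ring oxygen and the aryl group) and to one exocyclic oxygenated carbon. This is the atom set of a 2-arylchroman-4-one whose carbonyl carbon C4 has left the ring.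
4. In 39 the C1–C2 bond of the propane-1,3-diol is cut by an anti-aldol, the bond from ring B (the central phenol ring) to C2 by an aromatic Claisen rearrangement (allyl → arylacetic acid), and the benzylic C–C bond of the lactone by an auxiliary-controlled succinate alkylation.
5. Forward, the rings arise in the order chromone → flavanone → contracted dihydrobenzofuran (fragment 1), and lactone by reduction/lactonisation (fragment 2). The halves are joined by trans-selective lactone alkylation and six silyl ethers are removed last.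
6. Stereochemistry: dihydrobenzofuran C2 from the chiral diene and C3 from the stereospecific shift; lactone C4 from (R)-4-benzyloxazolidinone and C3 from C4 by anti alkylation; diol C1/C2 from (S)-4-benzyloxazolidinone in a magnesium-catalysed anti-aldol.

Key step: step 6

Assumption: the rhodium/diene addition to the chromone is taken to follow the facial model established for cyclic enones, so the (1S,4S)-diene should give the (2S)-flavanone; if the sense is the reverse, the (1R,4R)-diene is used and nothing else changes.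

**Fragment 1 (steps 1–11)**

Step 1
Reactants: 1 1-(2-hydroxy-3-methoxyphenyl)ethan-1-one
Product: 2 1-(5-bromo-2-hydroxy-3-methoxyphenyl)ethan-1-one
Conditions: NBS, MeCN, 0 °C → rt
Reagents that add atoms: N-bromosuccinimide, O=C1CCC(=O)N1Br
Why: Electrophilic aromatic bromination should go para to the free phenol, the only open position it activates, and NBS in MeCN spares the methyl ketone.

Step 2
Reactants: 2 1-(5-bromo-2-hydroxy-3-methoxyphenyl)ethan-1-one
Product: 4 6-bromo-8-methoxy-4H-chromen-4-one, via enaminone 3 (not isolated)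
Conditions: Me2NCH(OMe)2, toluene, 100 °C; then conc. HCl, CH2Cl2, 40 °C
Reagents that add atoms: N,N-dimethylformamide dimethyl acetal, COC(OC)N(C)C
Why: Condensation of the methyl ketone with the formamide acetal gives the o-hydroxyaryl enaminone, which in acid undergoes conjugate addition of the phenol oxygen and loss of dimethylamine (enaminone chromone synthesis).

Step 3
Reactants: 5 2-methoxy-4-(4,4,5,5-tetramethyl-1,3,2-dioxaborolan-2-yl)phenol
Product: 6 2-methoxy-4-(4,4,5,5-tetramethyl-1,3,2-dioxaborolan-2-yl)phenyl 4-methylbenzenesulfonate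
Conditions: TsCl, Et3N, DMAP (cat.), CH2Cl2, 0 °C → rt
Reagents that add atoms: 4-methylbenzenesulfonyl chloride, Cc1ccc(S(=O)(=O)Cl)cc1
Why: O-sulfonylation of the phenol installs the electron-withdrawing group needed in step 6, and the pinacol boronate is inert to these conditions.

Step 4
Reactants: 6 2-methoxy-4-(4,4,5,5-tetramethyl-1,3,2-dioxaborolan-2-yl)phenyl 4-methylbenzenesulfonate
Product: 7 {3-methoxy-4-[(4-methylbenzenesulfonyl)oxy]phenyl}boronic acid
Conditions: NaIO4, NH4OAc, acetone/H2O, rt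
Reagents that add atoms: water, O
Why: Periodate cleaves the pinacol released in the hydrolysis equilibrium and so drives the boronate to the free boronic acid, which transmetalates to rhodium far more readily than the ester; the tosylate is stable at this pH.

Step 5
Reactants: 4 6-bromo-8-methoxy-4H-chromen-4-one; 7 {3-methoxy-4-[(4-methylbenzenesulfonyl)oxy]phenyl}boronic acid
Product: 8 (2S)-6-bromo-8-methoxy-2-{3-methoxy-4-[(4-methylbenzenesulfonyl)oxy]phenyl}-2,3-dihydro-4H-chromen-4-one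
Conditions: [RhCl(C2H4)2]2 (2.5 mol%), (1S,4S)-2,5-diphenylbicyclo[2.2.2]octa-2,5-diene (6 mol%), KOH (0.2 equiv), toluene/H2O (10:1), 40 °C
Reagents that add atoms: none
Why: Hayashi–Miyaura asymmetric 1,4-addition: the aryl–rhodium species formed by transmetalation inserts the chromone C2=C3 bond on the enantioface selected by the C2-symmetric diene, which sets C2 as S, while the low base loading keeps the flavanone from ring opening and the tosylate and aryl bromide are inert to monovalent rhodium.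

Step 6
Reactants: 8 (2S)-6-bromo-8-methoxy-2-{3-methoxy-4-[(4-methylbenzenesulfonyl)oxy]phenyl}-2,3-dihydro-4H-chromen-4-one
Product: 10 methyl (2S,3S)-5-bromo-7-methoxy-2-{3-methoxy-4-[(4-methylbenzenesulfonyl)oxy]phenyl}-2,3-dihydro-1-benzofuran-3-carboxylate, via methyl enol ether 9 (not isolated)
Conditions: PhI(OAc)2 (1.3 equiv), conc. H2SO4 (0.5 equiv), HC(OMe)3, 0 °C → rt
Reagents that add atoms: trimethyl orthoformate, COC(OC)OC
Why: Acid and orthoformate turn the ketone into methyl enol ether 9 (in equilibrium with the dimethyl ketal); trivalent iodine adds to C3 on the face anti to the C2 aryl group while methanol returns to C4, and the fused arene carbon C4a then shifts from C4 to C3 with inversion as iodobenzene departs, leaving a dimethoxycarbenium ion at the former C4 that collapses to the methyl ester. The closest known reaction type is the oxidative ring contraction of flavanones to trans-2-aryl-2,3-dihydrobenzofuran-3-carboxylates by trivalent iodine or trivalent thallium in trimethyl orthoformate, a relative of the 1,2-aryl shift of aryl ketone acetals to arylacetic esters. The five-membered ring is not closed by a cyclisation: it arises by contraction of the six-membered pyranone when the new C3–C4a bond forms through a bridged phenonium transition state and C4 leaves the ring. The new stereocentre C3 is controlled by the existing C2 centre, because anti iodination followed by an invertive shift places the ester trans to the aryl group (2S,3S), the arrangement that is also thermodynamically preferred for this epimerisable ester; C2 itself is not touched. The step needs migration of the fused arene in preference to migration of the C2 aryl group (isoflavone) and to elimination (flavone): the tosylate makes the C2 aryl group electron-poor, the ring oxygen on C8a ortho to C4a stabilises the phenonium ion whereas bromine and methoxy sit meta to C4a and act only inductively, and the orthoformate medium keeps the substrate on the enol ether path.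

Step 7
Reactants: 10 methyl (2S,3S)-5-bromo-7-methoxy-2-{3-methoxy-4-[(4-methylbenzenesulfonyl)oxy]phenyl}-2,3-dihydro-1-benzofuran-3-carboxylate
Product: 11 4-[(2S,3R)-5-bromo-3-(hydroxymethyl)-7-methoxy-2,3-dihydro-1-benzofuran-2-yl]-2-methoxyphenyl 4-methylbenzenesulfonate
Conditions: iBu2AlH (3 equiv), CH2Cl2, −78 → 0 °C; aq. Rochelle salt
Reagents that add atoms: none
Why: Hydride reduction of the ester under non-basic conditions should give the primary alcohol without epimerising C3 or opening the ring by β-elimination of the aryloxide; the descriptor at C3 changes to R only through substituent priority, and the aryl bromide and tosylate survive.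

Step 8
Reactants: 11 4-[(2S,3R)-5-bromo-3-(hydroxymethyl)-7-methoxy-2,3-dihydro-1-benzofuran-2-yl]-2-methoxyphenyl 4-methylbenzenesulfonate
Product: 12 4-[(2S,3R)-5-bromo-3-(hydroxymethyl)-7-methoxy-2,3-dihydro-1-benzofuran-2-yl]-2-methoxyphenol
Conditions: KOH, MeOH/THF/H2O, 60 °C; then aq. NH4Cl
Reagents that add atoms: none
Why: Alkaline S–O cleavage of the aryl sulfonate frees the phenol now that no acidifying ester remains at C3, and the aryl bromide is inert to hydroxide.

Step 9
Reactants: 12 4-[(2S,3R)-5-bromo-3-(hydroxymethyl)-7-methoxy-2,3-dihydro-1-benzofuran-2-yl]-2-methoxyphenol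
Product: 13 (2S,3R)-5-bromo-3-{[(tert-butyldimethylsilyl)oxy]methyl}-2-{4-[(tert-butyldimethylsilyl)oxy]-3-methoxyphenyl}-7-methoxy-2,3-dihydro-1-benzofuran
Conditions: TBSCl (2.5 equiv), imidazole, DMF, rt
Reagents that add atoms: tert-butyldimethylsilyl chloride, CC(C)(C)[Si](C)(C)Cl
Why: Silylation of the phenol and the primary alcohol gives groups that tolerate organolithium and amide bases and leave together at the end with fluoride.

Step 10
Reactants: 13 (2S,3R)-5-bromo-3-{[(tert-butyldimethylsilyl)oxy]methyl}-2-{4-[(tert-butyldimethylsilyl)oxy]-3-methoxyphenyl}-7-methoxy-2,3-dihydro-1-benzofuran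
Product: 15 [(2S,3R)-3-{[(tert-butyldimethylsilyl)oxy]methyl}-2-{4-[(tert-butyldimethylsilyl)oxy]-3-methoxyphenyl}-7-methoxy-2,3-dihydro-1-benzofuran-5-yl]methanol, via aldehyde 14 (not isolated)
Conditions: n-BuLi, THF, −78 °C; DMF, −78 → 0 °C; then MeOH, NaBH4, 0 °C
Reagents that add atoms: N,N-dimethylformamide, CN(C)C=O
Why: Bromine–lithium exchange is faster than any attack on the silyl ethers at −78 °C, Bouveault formylation of the aryllithium gives the aldehyde, and borohydride reduces it in the same flask to the benzylic alcohol.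

Step 11
Reactants: 15 [(2S,3R)-3-{[(tert-butyldimethylsilyl)oxy]methyl}-2-{4-[(tert-butyldimethylsilyl)oxy]-3-methoxyphenyl}-7-methoxy-2,3-dihydro-1-benzofuran-5-yl]methanol
Product: 16 (2S,3R)-5-(bromomethyl)-3-{[(tert-butyldimethylsilyl)oxy]methyl}-2-{4-[(tert-butyldimethylsilyl)oxy]-3-methoxyphenyl}-7-methoxy-2,3-dihydro-1-benzofuran
Conditions: CBr4, PPh3, 2,6-lutidine, CH2Cl2, 0 °C; used directly
Reagents that add atoms: carbon tetrabromide, BrC(Br)(Br)Br
Why: Appel bromination converts the benzylic alcohol into the bromide under essentially neutral conditions that leave the silyl ethers and the benzylic ring C–O bond intact.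

**Fragment 2 (steps 12–25)**

Step 12
Reactants: 17 4-(hydroxymethyl)-2-methoxyphenol (vanillyl alcohol)
Product: 18 [3-methoxy-4-(prop-2-en-1-yloxy)phenyl]methanol
Conditions: allyl bromide, K2CO3, acetone, reflux
Reagents that add atoms: allyl bromide, C=CCBr
Why: Williamson etherification is selective for the phenoxide over the benzylic alcohol, and the allyl ether serves as protecting group and as the later source of C2 and C3 of the diol wing.

Step 13
Reactants: 18 [3-methoxy-4-(prop-2-en-1-yloxy)phenyl]methanol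
Product: 19 4-(bromomethyl)-2-methoxy-1-(prop-2-en-1-yloxy)benzene
Conditions: PBr3, Et2O, 0 °C
Reagents that add atoms: phosphorus tribromide, BrP(Br)Br
Why: Standard conversion of an electron-rich benzylic alcohol into the bromide; the allyl aryl ether is unaffected at 0 °C.

Step 14
Reactants: 20 4-(tert-butoxy)-4-oxobutanoic acid; 21 (4R)-4-benzyl-1,3-oxazolidin-2-one
Product: 23 tert-butyl 4-[(4R)-4-benzyl-2-oxo-1,3-oxazolidin-3-yl]-4-oxobutanoate, via mixed pivalic anhydride 22 (not isolated)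
Conditions: PivCl, Et3N, THF, −20 °C; then LiCl, 21, rt
Reagents that add atoms: none
Why: Mixed-anhydride N-acylation of the oxazolidinone under mild LiCl/Et3N conditions; the hindered pivaloyl carbonyl directs attack to the succinyl carbonyl.

Step 15
Reactants: 23 tert-butyl 4-[(4R)-4-benzyl-2-oxo-1,3-oxazolidin-3-yl]-4-oxobutanoate; 19 4-(bromomethyl)-2-methoxy-1-(prop-2-en-1-yloxy)benzene
Product: 24 tert-butyl (3R)-4-[(4R)-4-benzyl-2-oxo-1,3-oxazolidin-3-yl]-3-{[3-methoxy-4-(prop-2-en-1-yloxy)phenyl]methyl}-4-oxobutanoate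
Conditions: NaN(SiMe3)2, THF, −78 °C; then 19, −78 → −40 °C
Reagents that add atoms: none
Why: Evans-type asymmetric alkylation: the imide is deprotonated in preference to the tert-butyl ester, and the chelated (Z)-sodium enolate is benzylated on the face opposite the auxiliary benzyl group, which sets the new centre as R.

Step 16
Reactants: 24 tert-butyl (3R)-4-[(4R)-4-benzyl-2-oxo-1,3-oxazolidin-3-yl]-3-{[3-methoxy-4-(prop-2-en-1-yloxy)phenyl]methyl}-4-oxobutanoate
Product: 26 (4R)-4-{[3-methoxy-4-(prop-2-en-1-yloxy)phenyl]methyl}oxolan-2-one, via hydroxy ester 25 (not isolated)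
Conditions: LiBH4, MeOH (1 equiv), THF, 0 °C; then p-TsOH·H2O, CH2Cl2, rt
Reagents that add atoms: none
Why: Borohydride removes the auxiliary reductively from the activated imide while the tert-butyl ester survives, and acid then closes the γ-lactone by 5-exo-trig acyl substitution; the stereocentre is not enolisable and stays R.

Step 17
Reactants: 26 (4R)-4-{[3-methoxy-4-(prop-2-en-1-yloxy)phenyl]methyl}oxolan-2-one
Product: 27 (4R)-4-{[4-hydroxy-3-methoxy-5-(prop-2-en-1-yl)phenyl]methyl}oxolan-2-one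
Conditions: N,N-diethylaniline, 200 °C, sealed tube
Reagents that add atoms: none
Why: Aromatic Claisen rearrangement ([3,3]-sigmatropic shift then tautomerisation) delivers the allyl group to the only free ortho position, forming the ring B–carbon bond of the diol wing.

Step 18
Reactants: 27 (4R)-4-{[4-hydroxy-3-methoxy-5-(prop-2-en-1-yl)phenyl]methyl}oxolan-2-one
Product: 28 (4R)-4-{[4-[(tert-butyldimethylsilyl)oxy]-3-methoxy-5-(prop-2-en-1-yl)phenyl]methyl}oxolan-2-one
Conditions: TBSCl, imidazole, DMAP (cat.), DMF, 40 °C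
Reagents that add atoms: tert-butyldimethylsilyl chloride, CC(C)(C)[Si](C)(C)Cl
Why: Silylation masks the hindered phenol for the oxidative, basic and enolate steps that follow.

Step 19
Reactants: 28 (4R)-4-{[4-[(tert-butyldimethylsilyl)oxy]-3-methoxy-5-(prop-2-en-1-yl)phenyl]methyl}oxolan-2-one
Product: 29 {2-[(tert-butyldimethylsilyl)oxy]-3-methoxy-5-{[(3R)-5-oxooxolan-3-yl]methyl}phenyl}acetaldehyde
Conditions: OsO4 (2 mol%), NaIO4, 2,6-lutidine, dioxane/H2O, rt
Reagents that add atoms: sodium periodate, [Na+].[O-]I(=O)(=O)=O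
Why: Lemieux–Johnson cleavage (dihydroxylation then glycol fission) shortens the terminal alkene by one carbon to the arylacetaldehyde without touching the electron-rich arene.

Step 20
Reactants: 29 {2-[(tert-butyldimethylsilyl)oxy]-3-methoxy-5-{[(3R)-5-oxooxolan-3-yl]methyl}phenyl}acetaldehyde
Product: 30 {2-[(tert-butyldimethylsilyl)oxy]-3-methoxy-5-{[(3R)-5-oxooxolan-3-yl]methyl}phenyl}acetic acid
Conditions: NaClO2, NaH2PO4, 2-methyl-2-butene, t-BuOH/H2O, 0 °C → rt
Reagents that add atoms: sodium chlorite, [Na+].[O-]Cl=O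
Why: Pinnick oxidation takes the sensitive aldehyde to the acid under buffered conditions, with the alkene scavenger protecting the arene from hypochlorite.

Step 21
Reactants: 30 {2-[(tert-butyldimethylsilyl)oxy]-3-methoxy-5-{[(3R)-5-oxooxolan-3-yl]methyl}phenyl}acetic acid; 31 (4S)-4-benzyl-1,3-oxazolidin-2-one
Product: 33 (4S)-4-benzyl-3-({2-[(tert-butyldimethylsilyl)oxy]-3-methoxy-5-{[(3R)-5-oxooxolan-3-yl]methyl}phenyl}acetyl)-1,3-oxazolidin-2-one, via mixed pivalic anhydride 32 (not isolated)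
Conditions: PivCl, Et3N, THF, −20 °C; then LiCl, 31, rt
Reagents that add atoms: none
Why: Mixed-anhydride N-acylation under LiCl/Et3N conditions is mild enough for the lactone and the aryl silyl ether.

Step 22
Reactants: 34 4-hydroxy-3-methoxybenzaldehyde (vanillin)
Product: 35 4-[(tert-butyldimethylsilyl)oxy]-3-methoxybenzaldehyde
Conditions: TBSCl, imidazole, CH2Cl2, rt
Reagents that add atoms: tert-butyldimethylsilyl chloride, CC(C)(C)[Si](C)(C)Cl
Why: Routine phenol silylation gives the aldehyde partner in the same protecting-group family as the rest of the route.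

Step 23
Reactants: 33 (4S)-4-benzyl-3-({2-[(tert-butyldimethylsilyl)oxy]-3-methoxy-5-{[(3R)-5-oxooxolan-3-yl]methyl}phenyl}acetyl)-1,3-oxazolidin-2-one; 35 4-[(tert-butyldimethylsilyl)oxy]-3-methoxybenzaldehyde
Product: 37 (4S)-4-benzyl-3-[(2R,3S)-2-{2-[(tert-butyldimethylsilyl)oxy]-3-methoxy-5-{[(3R)-5-oxooxolan-3-yl]methyl}phenyl}-3-{4-[(tert-butyldimethylsilyl)oxy]-3-methoxyphenyl}-3-hydroxypropanoyl]-1,3-oxazolidin-2-one, via trimethylsilyl ether 36 (not isolated)
Conditions: MgCl2 (20 mol%), Et3N, Me3SiCl, EtOAc, rt; then CF3CO2H (cat.), MeOH, rt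
Reagents that add atoms: none
Why: Magnesium halide-catalysed direct anti-aldol of an N-acyloxazolidinone with an aromatic aldehyde: soft enolisation gives the chelated (Z)-magnesium enolate, the aldehyde adds on the face opposite the auxiliary benzyl group through a boat-like transition state to give the 2,3-anti adduct (2R,3S), silylation of the aldolate turns the catalyst over and blocks retro-aldol, and the lactone is not enolised by Et3N.

Step 24
Reactants: 37 (4S)-4-benzyl-3-[(2R,3S)-2-{2-[(tert-butyldimethylsilyl)oxy]-3-methoxy-5-{[(3R)-5-oxooxolan-3-yl]methyl}phenyl}-3-{4-[(tert-butyldimethylsilyl)oxy]-3-methoxyphenyl}-3-hydroxypropanoyl]-1,3-oxazolidin-2-one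
Product: 38 (4R)-4-{[4-[(tert-butyldimethylsilyl)oxy]-3-[(1S,2S)-1-{4-[(tert-butyldimethylsilyl)oxy]-3-methoxyphenyl}-1,3-dihydroxypropan-2-yl]-5-methoxyphenyl]methyl}oxolan-2-one
Conditions: NaBH4, THF/H2O (4:1), 0 °C
Reagents that add atoms: none
Why: Borohydride in aqueous THF reduces the twisted, doubly activated exocyclic imide carbonyl much faster than the γ-lactone, releasing the auxiliary and giving the anti-1,3-diol with both centres unchanged in space (descriptors 1S,2S).

Step 25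
Reactants: 38 (4R)-4-{[4-[(tert-butyldimethylsilyl)oxy]-3-[(1S,2S)-1-{4-[(tert-butyldimethylsilyl)oxy]-3-methoxyphenyl}-1,3-dihydroxypropan-2-yl]-5-methoxyphenyl]methyl}oxolan-2-one
Product: 39 (4R)-4-{[3-[(1S,2S)-1,3-bis[(tert-butyldimethylsilyl)oxy]-1-{4-[(tert-butyldimethylsilyl)oxy]-3-methoxyphenyl}propan-2-yl]-4-[(tert-butyldimethylsilyl)oxy]-5-methoxyphenyl]methyl}oxolan-2-one
Conditions: TBSOTf (3 equiv), 2,6-lutidine, CH2Cl2, −78 → 0 °C
Reagents that add atoms: tert-butyldimethylsilyl trifluoromethanesulfonate, CC(C)(C)[Si](C)(C)OS(=O)(=O)C(F)(F)F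
Why: The silyl triflate caps the primary and the hindered benzylic hydroxyl so that no acidic proton competes with lactone enolisation in the next step.

**Union and deprotection (steps 26–27)**

Step 26
Reactants: 39 (4R)-4-{[3-[(1S,2S)-1,3-bis[(tert-butyldimethylsilyl)oxy]-1-{4-[(tert-butyldimethylsilyl)oxy]-3-methoxyphenyl}propan-2-yl]-4-[(tert-butyldimethylsilyl)oxy]-5-methoxyphenyl]methyl}oxolan-2-one; 16 (2S,3R)-5-(bromomethyl)-3-{[(tert-butyldimethylsilyl)oxy]methyl}-2-{4-[(tert-butyldimethylsilyl)oxy]-3-methoxyphenyl}-7-methoxy-2,3-dihydro-1-benzofuran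
Product: 40 hexakis(tert-butyldimethylsilyl) ether of the target: the (3R,4R)-trans-3,4-dibenzyloxolan-2-one carrying the (2S,3R)-dihydrobenzofuranylmethyl group on C3 and the (1S,2S)-diol-wing benzyl group on C4, with all six hydroxyl groups silylated
Conditions: LiN(SiMe3)2, THF, −78 °C; then 16, DMPU, −78 → −30 °C
Reagents that add atoms: none
Why: Alkylation of the lithium enolate of a β-substituted γ-butyrolactone with a benzylic bromide occurs anti to the C4 substituent, so the existing C4 centre sets C3 as R (trans), as in the standard dibenzylbutyrolactone lignan alkylation.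

Step 27
Reactants: 40 hexakis(tert-butyldimethylsilyl) ether of the target
Product: 41 (3R,4R)-3-{[(2S,3R)-2-(4-hydroxy-3-methoxyphenyl)-3-(hydroxymethyl)-7-methoxy-2,3-dihydro-1-benzofuran-5-yl]methyl}-4-({3-[(1S,2S)-1,3-dihydroxy-1-(4-hydroxy-3-methoxyphenyl)propan-2-yl]-4-hydroxy-5-methoxyphenyl}methyl)oxolan-2-one (CNP0199264.2)
Conditions: Bu4NF, AcOH (1:1, excess), THF, 0 °C → rt
Reagents that add atoms: none
Why: Buffered fluoride removes all six silyl ethers near neutrality, which should avoid acid-induced ionisation of the benzylic carbinol (cyclisation onto the ring B phenol, epimerisation) and base-induced opening of the lactone or the dihydrobenzofuran.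

**Compound list**
1 | 1-(2-hydroxy-3-methoxyphenyl)ethan-1-one | CC(=O)c1cccc(OC)c1O | starting material
2 | 1-(5-bromo-2-hydroxy-3-methoxyphenyl)ethan-1-one | CC(=O)c1cc(Br)cc(OC)c1O | intermediate
3 | (E)-1-(5-bromo-2-hydroxy-3-methoxyphenyl)-3-(dimethylamino)prop-2-en-1-one (formed in situ) | CN(C)/C=C/C(=O)c1cc(Br)cc(OC)c1O | intermediate
4 | 6-bromo-8-methoxy-4H-chromen-4-one | O=c1ccoc2c(OC)cc(Br)cc12 | intermediate
5 | 2-methoxy-4-(4,4,5,5-tetramethyl-1,3,2-dioxaborolan-2-yl)phenol | COc1cc(B2OC(C)(C)C(C)(C)O2)ccc1O | starting material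
6 | 2-methoxy-4-(4,4,5,5-tetramethyl-1,3,2-dioxaborolan-2-yl)phenyl 4-methylbenzenesulfonate | COc1cc(B2OC(C)(C)C(C)(C)O2)ccc1OS(=O)(=O)c1ccc(C)cc1 | intermediate
7 | {3-methoxy-4-[(4-methylbenzenesulfonyl)oxy]phenyl}boronic acid | COc1cc(B(O)O)ccc1OS(=O)(=O)c1ccc(C)cc1 | intermediate
8 | (2S)-6-bromo-8-methoxy-2-{3-methoxy-4-[(4-methylbenzenesulfonyl)oxy]phenyl}-2,3-dihydro-4H-chromen-4-one | Brc1cc(OC)c2c(c1)C(=O)C[C@@H](c1ccc(OS(=O)(=O)c3ccc(C)cc3)c(OC)c1)O2 | intermediate
9 | (2S)-6-bromo-4,8-dimethoxy-2-{3-methoxy-4-[(4-methylbenzenesulfonyl)oxy]phenyl}-2H-chromene (formed in situ) | Brc1cc(OC)c2c(c1)C(OC)=C[C@@H](c1ccc(OS(=O)(=O)c3ccc(C)cc3)c(OC)c1)O2 | intermediate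
10 | methyl (2S,3S)-5-bromo-7-methoxy-2-{3-methoxy-4-[(4-methylbenzenesulfonyl)oxy]phenyl}-2,3-dihydro-1-benzofuran-3-carboxylate (trans) | Brc1cc(OC)c2c(c1)[C@H](C(=O)OC)[C@@H](c1ccc(OS(=O)(=O)c3ccc(C)cc3)c(OC)c1)O2 | intermediate
11 | 4-[(2S,3R)-5-bromo-3-(hydroxymethyl)-7-methoxy-2,3-dihydro-1-benzofuran-2-yl]-2-methoxyphenyl 4-methylbenzenesulfonate | Brc1cc(OC)c2c(c1)[C@H](CO)[C@@H](c1ccc(OS(=O)(=O)c3ccc(C)cc3)c(OC)c1)O2 | intermediate
12 | 4-[(2S,3R)-5-bromo-3-(hydroxymethyl)-7-methoxy-2,3-dihydro-1-benzofuran-2-yl]-2-methoxyphenol | Brc1cc(OC)c2c(c1)[C@H](CO)[C@@H](c1ccc(O)c(OC)c1)O2 | intermediate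
13 | (2S,3R)-5-bromo-3-{[(tert-butyldimethylsilyl)oxy]methyl}-2-{4-[(tert-butyldimethylsilyl)oxy]-3-methoxyphenyl}-7-methoxy-2,3-dihydro-1-benzofuran | Brc1cc(OC)c2c(c1)[C@H](CO[Si](C)(C)C(C)(C)C)[C@@H](c1ccc(O[Si](C)(C)C(C)(C)C)c(OC)c1)O2 | intermediate
14 | (2S,3R)-3-{[(tert-butyldimethylsilyl)oxy]methyl}-2-{4-[(tert-butyldimethylsilyl)oxy]-3-methoxyphenyl}-7-methoxy-2,3-dihydro-1-benzofuran-5-carbaldehyde (formed in situ) | O=Cc1cc(OC)c2c(c1)[C@H](CO[Si](C)(C)C(C)(C)C)[C@@H](c1ccc(O[Si](C)(C)C(C)(C)C)c(OC)c1)O2 | intermediate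
15 | [(2S,3R)-3-{[(tert-butyldimethylsilyl)oxy]methyl}-2-{4-[(tert-butyldimethylsilyl)oxy]-3-methoxyphenyl}-7-methoxy-2,3-dihydro-1-benzofuran-5-yl]methanol | OCc1cc(OC)c2c(c1)[C@H](CO[Si](C)(C)C(C)(C)C)[C@@H](c1ccc(O[Si](C)(C)C(C)(C)C)c(OC)c1)O2 | intermediate
16 | (2S,3R)-5-(bromomethyl)-3-{[(tert-butyldimethylsilyl)oxy]methyl}-2-{4-[(tert-butyldimethylsilyl)oxy]-3-methoxyphenyl}-7-methoxy-2,3-dihydro-1-benzofuran | BrCc1cc(OC)c2c(c1)[C@H](CO[Si](C)(C)C(C)(C)C)[C@@H](c1ccc(O[Si](C)(C)C(C)(C)C)c(OC)c1)O2 | intermediate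
17 | 4-(hydroxymethyl)-2-methoxyphenol (vanillyl alcohol) | COc1cc(CO)ccc1O | starting material
18 | [3-methoxy-4-(prop-2-en-1-yloxy)phenyl]methanol | C=CCOc1ccc(CO)cc1OC | intermediate
19 | 4-(bromomethyl)-2-methoxy-1-(prop-2-en-1-yloxy)benzene | C=CCOc1ccc(CBr)cc1OC | intermediate
20 | 4-(tert-butoxy)-4-oxobutanoic acid | CC(C)(C)OC(=O)CCC(=O)O | starting material
21 | (4R)-4-benzyl-1,3-oxazolidin-2-one | O=C1N[C@H](Cc2ccccc2)CO1 | starting material
22 | 4-(tert-butoxy)-4-oxobutanoic pivalic anhydride (formed in situ) | CC(C)(C)OC(=O)CCC(=O)OC(=O)C(C)(C)C | intermediate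
23 | tert-butyl 4-[(4R)-4-benzyl-2-oxo-1,3-oxazolidin-3-yl]-4-oxobutanoate | CC(C)(C)OC(=O)CCC(=O)N1[C@H](Cc2ccccc2)COC1=O | intermediate
24 | tert-butyl (3R)-4-[(4R)-4-benzyl-2-oxo-1,3-oxazolidin-3-yl]-3-{[3-methoxy-4-(prop-2-en-1-yloxy)phenyl]methyl}-4-oxobutanoate | CC(C)(C)OC(=O)C[C@@H](Cc1ccc(OCC=C)c(OC)c1)C(=O)N1[C@H](Cc2ccccc2)COC1=O | intermediate
25 | tert-butyl (3R)-3-(hydroxymethyl)-4-[3-methoxy-4-(prop-2-en-1-yloxy)phenyl]butanoate (formed in situ) | CC(C)(C)OC(=O)C[C@@H](Cc1ccc(OCC=C)c(OC)c1)CO | intermediate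
26 | (4R)-4-{[3-methoxy-4-(prop-2-en-1-yloxy)phenyl]methyl}oxolan-2-one | O=C1C[C@@H](Cc2ccc(OCC=C)c(OC)c2)CO1 | intermediate
27 | (4R)-4-{[4-hydroxy-3-methoxy-5-(prop-2-en-1-yl)phenyl]methyl}oxolan-2-one | O=C1C[C@@H](Cc2cc(CC=C)c(O)c(OC)c2)CO1 | intermediate
28 | (4R)-4-{[4-[(tert-butyldimethylsilyl)oxy]-3-methoxy-5-(prop-2-en-1-yl)phenyl]methyl}oxolan-2-one | O=C1C[C@@H](Cc2cc(CC=C)c(O[Si](C)(C)C(C)(C)C)c(OC)c2)CO1 | intermediate
29 | {2-[(tert-butyldimethylsilyl)oxy]-3-methoxy-5-{[(3R)-5-oxooxolan-3-yl]methyl}phenyl}acetaldehyde | O=C1C[C@@H](Cc2cc(CC=O)c(O[Si](C)(C)C(C)(C)C)c(OC)c2)CO1 | intermediate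
30 | {2-[(tert-butyldimethylsilyl)oxy]-3-methoxy-5-{[(3R)-5-oxooxolan-3-yl]methyl}phenyl}acetic acid | O=C1C[C@@H](Cc2cc(CC(=O)O)c(O[Si](C)(C)C(C)(C)C)c(OC)c2)CO1 | intermediate
31 | (4S)-4-benzyl-1,3-oxazolidin-2-one | O=C1N[C@@H](Cc2ccccc2)CO1 | starting material
32 | mixed pivalic anhydride of acid 30 (formed in situ) | O=C1C[C@@H](Cc2cc(CC(=O)OC(=O)C(C)(C)C)c(O[Si](C)(C)C(C)(C)C)c(OC)c2)CO1 | intermediate
33 | (4S)-4-benzyl-3-({2-[(tert-butyldimethylsilyl)oxy]-3-methoxy-5-{[(3R)-5-oxooxolan-3-yl]methyl}phenyl}acetyl)-1,3-oxazolidin-2-one | O=C1C[C@@H](Cc2cc(CC(=O)N3[C@@H](Cc4ccccc4)COC3=O)c(O[Si](C)(C)C(C)(C)C)c(OC)c2)CO1 | intermediate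
34 | 4-hydroxy-3-methoxybenzaldehyde (vanillin) | COc1cc(C=O)ccc1O | starting material
35 | 4-[(tert-butyldimethylsilyl)oxy]-3-methoxybenzaldehyde | COc1cc(C=O)ccc1O[Si](C)(C)C(C)(C)C | intermediate
36 | 3-O-trimethylsilyl ether of aldol adduct 37, (2R,3S) (formed in situ) | O=C1C[C@@H](Cc2cc([C@@H](C(=O)N3[C@@H](Cc4ccccc4)COC3=O)[C@H](O[Si](C)(C)C)c3ccc(O[Si](C)(C)C(C)(C)C)c(OC)c3)c(O[Si](C)(C)C(C)(C)C)c(OC)c2)CO1 | intermediate
37 | (4S)-4-benzyl-3-[(2R,3S)-2-{2-[(tert-butyldimethylsilyl)oxy]-3-methoxy-5-{[(3R)-5-oxooxolan-3-yl]methyl}phenyl}-3-{4-[(tert-butyldimethylsilyl)oxy]-3-methoxyphenyl}-3-hydroxypropanoyl]-1,3-oxazolidin-2-one | O=C1C[C@@H](Cc2cc([C@@H](C(=O)N3[C@@H](Cc4ccccc4)COC3=O)[C@H](O)c3ccc(O[Si](C)(C)C(C)(C)C)c(OC)c3)c(O[Si](C)(C)C(C)(C)C)c(OC)c2)CO1 | intermediate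
38 | (4R)-4-{[4-[(tert-butyldimethylsilyl)oxy]-3-[(1S,2S)-1-{4-[(tert-butyldimethylsilyl)oxy]-3-methoxyphenyl}-1,3-dihydroxypropan-2-yl]-5-methoxyphenyl]methyl}oxolan-2-one | O=C1C[C@@H](Cc2cc([C@@H](CO)[C@H](O)c3ccc(O[Si](C)(C)C(C)(C)C)c(OC)c3)c(O[Si](C)(C)C(C)(C)C)c(OC)c2)CO1 | intermediate
39 | (4R)-4-{[3-[(1S,2S)-1,3-bis[(tert-butyldimethylsilyl)oxy]-1-{4-[(tert-butyldimethylsilyl)oxy]-3-methoxyphenyl}propan-2-yl]-4-[(tert-butyldimethylsilyl)oxy]-5-methoxyphenyl]methyl}oxolan-2-one | O=C1C[C@@H](Cc2cc([C@@H](CO[Si](C)(C)C(C)(C)C)[C@H](O[Si](C)(C)C(C)(C)C)c3ccc(O[Si](C)(C)C(C)(C)C)c(OC)c3)c(O[Si](C)(C)C(C)(C)C)c(OC)c2)CO1 | intermediate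
40 | hexakis(tert-butyldimethylsilyl) ether of the target, (3R,4R)-lactone, (2S,3R)-dihydrobenzofuran, (1S,2S)-diol wing | O=C1[C@H](Cc2cc(OC)c3c(c2)[C@H](CO[Si](C)(C)C(C)(C)C)[C@@H](c2ccc(O[Si](C)(C)C(C)(C)C)c(OC)c2)O3)[C@@H](Cc2cc([C@@H](CO[Si](C)(C)C(C)(C)C)[C@H](O[Si](C)(C)C(C)(C)C)c3ccc(O[Si](C)(C)C(C)(C)C)c(OC)c3)c(O[Si](C)(C)C(C)(C)C)c(OC)c2)CO1 | intermediate
41 | (3R,4R)-3-{[(2S,3R)-2-(4-hydroxy-3-methoxyphenyl)-3-(hydroxymethyl)-7-methoxy-2,3-dihydro-1-benzofuran-5-yl]methyl}-4-({3-[(1S,2S)-1,3-dihydroxy-1-(4-hydroxy-3-methoxyphenyl)propan-2-yl]-4-hydroxy-5-methoxyphenyl}methyl)oxolan-2-one | COc1cc([C@@H](O)[C@H](CO)c2cc(C[C@H]3COC(=O)[C@@H]3Cc3cc(OC)c4c(c3)[C@H](CO)[C@@H](c3ccc(O)c(OC)c3)O4)cc(OC)c2O)ccc1O | target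

**Step count and risks**
Total: 27 steps. Longest linear sequence: 14 steps (17 → 41 through steps 12, 13, 15–21 and 23–27); the dihydrobenzofuran branch is 11 steps (steps 1, 2, 5–11, 26, 27).

The three steps most likely to fail:

1. Step 23 (anti-aldol). The ortho-silyloxy arylacetyl imide may enolise slowly under the soft conditions, and the acidic benzylic α-centre may epimerise under Et3N, so that the anti/syn ratio erodes or conversion with the electron-rich aldehyde stalls. The fallback replaces catalytic soft enolisation by a preformed boron enolate reacting through an open transition state. It sets out from acid 30, which through anhydride 32 acylates the same auxiliary 31 to give (4S)-4-benzyl-3-({2-[(tert-butyldimethylsilyl)oxy]-3-methoxy-5-{[(3R)-5-oxooxolan-3-yl]methyl}phenyl}acetyl)-1,3-oxazolidin-2-one F1 (identical to 33). Its dibutylboron (Z)-enolate (Bu2BOSO2CF3, iPr2NEt, CH2Cl2, −78 °C) is added to aldehyde 35 precomplexed with Et2AlCl; the enolate face is fixed by the (S)-auxiliary and the Lewis-acid-bound aldehyde reacts anti, which should give the (2R,3S)-anti adduct carrying the (4S)-auxiliary F2 (identical to 37). Reduction with NaBH4 as in step 24 returns to the route at diol 38.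

2. Step 6 (ring contraction). Elimination of the C3 iodane to the flavone may outrun the shift because bromine lowers the migratory aptitude of the fused arene, and acid-promoted opening and reclosure of the flavanone may erode enantiopurity during a slow reaction. The fallback keeps the contraction but runs it on the more electron-rich bromine-free arene and introduces bromine afterwards. It sets out from acetophenone 1, which with Me2NCH(OMe)2 gives (E)-3-(dimethylamino)-1-(2-hydroxy-3-methoxyphenyl)prop-2-en-1-one F3 and with HCl 8-methoxy-4H-chromen-4-one F4. Rhodium/diene addition of boronic acid 7 as in step 5 gives (2S)-8-methoxy-2-{3-methoxy-4-[(4-methylbenzenesulfonyl)oxy]phenyl}-2,3-dihydro-4H-chromen-4-one F5. PhI(OAc)2/H2SO4 in HC(OMe)3 then leads through (2S)-4,8-dimethoxy-2-{3-methoxy-4-[(4-methylbenzenesulfonyl)oxy]phenyl}-2H-chromene F6 to methyl (2S,3S)-7-methoxy-2-{3-methoxy-4-[(4-methylbenzenesulfonyl)oxy]phenyl}-2,3-dihydro-1-benzofuran-3-carboxylate F7. Bromination with NBS in MeCN, expected para to the furan oxygen on the more electron-rich ring, returns to the route at ester 10.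

3. Step 24 (reductive removal of the auxiliary). Hydride may attack the γ-lactone in competition with the imide, or the β-hydroxy imide may undergo retro-aldol cleavage in the basic aqueous borohydride medium. The fallback separates auxiliary cleavage from reduction. It sets out from aldol adduct 37, whose hydroxyl is silylated (TBSOTf, 2,6-lutidine) to the (2R,3S)-3-O-tert-butyldimethylsilyl imide F8. LiOH/H2O2 (THF/H2O, 0 °C), followed by acidification so that any opened lactone recloses, should give the (2R,3S)-carboxylic acid F9. BH3·SMe2 (THF, 0 °C) reduces the acid in preference to the lactone to the (1S,2S)-primary alcohol F10. Silylation with TBSCl/imidazole returns to the route at 39, bypassing 38.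

**Further compounds**
F1 | step 23 | (4S)-4-benzyl-3-({2-[(tert-butyldimethylsilyl)oxy]-3-methoxy-5-{[(3R)-5-oxooxolan-3-yl]methyl}phenyl}acetyl)-1,3-oxazolidin-2-one (identical to 33) | O=C1C[C@@H](Cc2cc(CC(=O)N3[C@@H](Cc4ccccc4)COC3=O)c(O[Si](C)(C)C(C)(C)C)c(OC)c2)CO1
F2 | step 23 | (4S)-4-benzyl-3-[(2R,3S)-2-{2-[(tert-butyldimethylsilyl)oxy]-3-methoxy-5-{[(3R)-5-oxooxolan-3-yl]methyl}phenyl}-3-{4-[(tert-butyldimethylsilyl)oxy]-3-methoxyphenyl}-3-hydroxypropanoyl]-1,3-oxazolidin-2-one (identical to 37, here made from the boron enolate) | O=C1C[C@@H](Cc2cc([C@@H](C(=O)N3[C@@H](Cc4ccccc4)COC3=O)[C@H](O)c3ccc(O[Si](C)(C)C(C)(C)C)c(OC)c3)c(O[Si](C)(C)C(C)(C)C)c(OC)c2)CO1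
F3 | step 6 | (E)-3-(dimethylamino)-1-(2-hydroxy-3-methoxyphenyl)prop-2-en-1-one | CN(C)/C=C/C(=O)c1cccc(OC)c1O
F4 | step 6 | 8-methoxy-4H-chromen-4-one | O=c1ccoc2c(OC)cccc12
F5 | step 6 | (2S)-8-methoxy-2-{3-methoxy-4-[(4-methylbenzenesulfonyl)oxy]phenyl}-2,3-dihydro-4H-chromen-4-one | c1cc(OC)c2c(c1)C(=O)C[C@@H](c1ccc(OS(=O)(=O)c3ccc(C)cc3)c(OC)c1)O2
F6 | step 6 | (2S)-4,8-dimethoxy-2-{3-methoxy-4-[(4-methylbenzenesulfonyl)oxy]phenyl}-2H-chromene | c1cc(OC)c2c(c1)C(OC)=C[C@@H](c1ccc(OS(=O)(=O)c3ccc(C)cc3)c(OC)c1)O2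
F7 | step 6 | methyl (2S,3S)-7-methoxy-2-{3-methoxy-4-[(4-methylbenzenesulfonyl)oxy]phenyl}-2,3-dihydro-1-benzofuran-3-carboxylate | c1cc(OC)c2c(c1)[C@H](C(=O)OC)[C@@H](c1ccc(OS(=O)(=O)c3ccc(C)cc3)c(OC)c1)O2
F8 | step 24 | (4S)-4-benzyl-3-[(2R,3S)-3-[(tert-butyldimethylsilyl)oxy]-2-{2-[(tert-butyldimethylsilyl)oxy]-3-methoxy-5-{[(3R)-5-oxooxolan-3-yl]methyl}phenyl}-3-{4-[(tert-butyldimethylsilyl)oxy]-3-methoxyphenyl}propanoyl]-1,3-oxazolidin-2-one | O=C1C[C@@H](Cc2cc([C@@H](C(=O)N3[C@@H](Cc4ccccc4)COC3=O)[C@H](O[Si](C)(C)C(C)(C)C)c3ccc(O[Si](C)(C)C(C)(C)C)c(OC)c3)c(O[Si](C)(C)C(C)(C)C)c(OC)c2)CO1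
F9 | step 24 | (2R,3S)-3-[(tert-butyldimethylsilyl)oxy]-2-{2-[(tert-butyldimethylsilyl)oxy]-3-methoxy-5-{[(3R)-5-oxooxolan-3-yl]methyl}phenyl}-3-{4-[(tert-butyldimethylsilyl)oxy]-3-methoxyphenyl}propanoic acid | O=C1C[C@@H](Cc2cc([C@@H](C(=O)O)[C@H](O[Si](C)(C)C(C)(C)C)c3ccc(O[Si](C)(C)C(C)(C)C)c(OC)c3)c(O[Si](C)(C)C(C)(C)C)c(OC)c2)CO1
F10 | step 24 | (4R)-4-{[4-[(tert-butyldimethylsilyl)oxy]-3-[(1S,2S)-1-[(tert-butyldimethylsilyl)oxy]-1-{4-[(tert-butyldimethylsilyl)oxy]-3-methoxyphenyl}-3-hydroxypropan-2-yl]-5-methoxyphenyl]methyl}oxolan-2-one | O=C1C[C@@H](Cc2cc([C@@H](CO)[C@H](O[Si](C)(C)C(C)(C)C)c3ccc(O[Si](C)(C)C(C)(C)C)c(OC)c3)c(O[Si](C)(C)C(C)(C)C)c(OC)c2)CO1
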